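The slowest thing in this flask, once each step is turned into a half-life at the charged amounts and taken by itself, is the leak of substrate and partner straight to side product A, at 72 h, so you can set that leak aside and watch the quicker part: substrate and partner give the intermediate with a forward half-life of 1.9 h, and the intermediate has two exits, to target in 5.1 h and, with a further partner, to side product B in 2.7 h.

common to all: substrate 0.10 M; partner 0.130 M

| run | time |
|---|---|
| summer | 20 h |
| dusk | 60 h |
| noon | 180 h |

* which of these there is most of at the end, counted by the substrate in it, summer (side product B / target / isomer of the product / substrate)
* which of these there is most of at the end, counted by the substrate in it, dusk (side product B / target / isomer of the product / substrate)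
* which of these there is most of at the end, counted by the substrate in it, noon (side product B / target / isomer of the product / substrate)
* how much there is at the end of the one of these that leads, in percent of the substrate charged: summer
* how much there is at the end of the one of these that leads, in percent of the substrate charged: dusk
* how much there is at the end of the one of these that leads, in percent of the substrate charged: noon

    substrate + partner ⇌ intermediate (K1 = 14.5 M⁻¹, k1 = 2.80 M⁻¹ h⁻¹)
    intermediate → target (k2 = 0.135 h⁻¹)
    substrate + partner → side product A (k3 = 0.0737 M⁻¹ h⁻¹)
    partner + intermediate → side product B (k4 = 1.99 M⁻¹ h⁻¹)
    target ⇌ isomer of the product (K5 = 8.2, k5 = 0.142 h⁻¹)
    substrate ⇌ dormant form (K6 = 0.90, k6 = 0.0245 h⁻¹)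
    crystals ⇌ target, rate k7*(cs7 - [target]) while solid is left; crystals form when [target] > cs7 (cs7 = 0.056 M, k7 = 3.83 h⁻¹)

The bench habit says that a partner charged at 1.30 times the substrate is in excess, so you hold [partner] at its charge (the pseudo-first-order view) and read the exits from those half-lives: 1.92 parts side product B to one part target, which sends 65.8% of the substrate to side product B. But each substrate reaching side product B costs two partners and each reaching target costs one, so that rule asks for 0.166 M of partner, more than the 0.130 M charged. There the rule stops: partner is the limiting reagent, and [partner] must fall during the run.

What you carry instead is the crossing level 0.0678 M, the [partner] at which the intermediate leaves equally by both exits, reckoned as the rate constant of the target exit over that of the side product B exit; above it side product B takes the bigger share, below it target does. Adding up the exits while [partner] falls from its charge down to zero, you get 0.0534 M through target, and the partner remaining gives 0.0383 M of side product B. The 4.35 h relaxation between target and isomer of the product in noon is shorter than the 180 h of that run, so I split the target route between the two by its equilibrium constant, 8.2 parts isomer to one part target, and the dissolved target at that split stays below its solubility, so I expect no crystals. Taking noon as that long run, since 180 h is longer than the slowest half-life, my reckoning has 0.0476 M of isomer, so isomer of the product leads at 47.6%. For summer and dusk I commit to no figure.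

The forecast gives side product B at 30% for summer, isomer of the product at 37% for dusk and isomer of the product at 45% for noon, saying of side product B that “it takes two partners per substrate and stalls as partner runs down”. Its noon figure is lower than mine.

The simulation gives side product B at 29.6% for summer, isomer of the product at 38.8% for dusk and isomer of the product at 46.1% for noon.

In summer, partner reads 0.0426 M at 10.0 h, below the crossing level, and from then to 20.0 h side product B gains 5 percentage points while target and isomer together gain 9.4 points. The neighbouring flask is noon with 0.22 M of partner, 3.24 times the crossing level and more than the 0.200 M that two partners per substrate take. Its partner ends at 0.0604 M, so the same sum gives 0.0336 M through target, and 29.9% as isomer. That flask reads 32.0% isomer at 180 h, and side product B leads at 59.9%.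

The constants used here stand for no real mixture; the rest is arithmetic.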